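All runs were computed with made-up constants, and the scatter is random.

4 questions stand on one flask of Z, the same flask that the delta run has followed so far, and the eta run holds twice the charge.

| flask | Z | temperature | remark | time |
|---|---|---|---|---|
| delta | 0.20 M | 25 °C | the very flask that is asked about, followed so far |  |
| eta | 0.40 M | 25 °C | run made earlier |  |
| flask | 0.20 M | 25 °C |  | 8.0 d |

| run | time / d | Q / % | Z / % |
|---|---|---|---|
| delta | 0.833 | 37.2 | 5.4 |
| delta | 1.67 | 27.8 | 4.7 |
| delta | 3.00 | 23.3 | 4.6 |
| delta | 4.00 | 22.8 | 3.4 |
| delta | 5.00 | 21.7 | 0.5 |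
| delta | 6.00 | 22.8 | 4.4 |
| eta | 0.208 | 48.9 | 4.9 |
| eta | 0.625 | 52.4 | 3.6 |
| eta | 1.04 | 48.0 | 2.6 |
| eta | 1.67 | 44.7 | 2.4 |
| eta | 2.50 | 39.6 | 3.2 |
| eta | 3.00 | 37.5 | 3.5 |
| eta | 4.00 | 32.4 | 2.8 |

(standard deviation of a reading: 1 percentage point)

- Q, in percent of the Z first charged, at 8.0 d
- the remedy with the largest gain of Q, or "none" below 2 percentage points (cedar / maple / oak / none)
- Q present, in percent of the Z first charged, after cedar
- Q present, in percent of the Z first charged, after maple

- cedar: at 8.0 d raise the temperature by 20 K, then wait 4.0 d
- maple: at 8.0 d add Z, 50.0% of the amount charged, then wait 4.0 d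
- oak: change nothing and wait 4.0 d more

- the volume of additions can be left aside
- what was read earlier has a scatter of 1 percentage point, one standard deviation
- a reading or a percentage of Q counts all its forms, free or not
- the earlier runs do not show what temperature does; that part of a forecast is a guess
- a reading of Z is of its free form alone

A bench rule says that a change is over after 5 half-lives. In delta, Q sits near 22.6% from 3.00 d on. Its excess over that level shrinks between the first two readings at a pace that reads as a half-life of 0.559 d. By 8.0 d this flask has then had 14.3 half-lives, well past the rule's 5, so the reckoning here puts now near that level and expects nothing from oak. This count belongs to the delta loading, since Q in eta still stands at 32.4% at 4.00 d and is falling.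

The rule tells when a flask stops, but not what stopped it, and there it ends. Delta's late free Z averages 3.23%, and the readings of Q and Z together do not add up to the charge. The rest, the charge minus Q minus free Z, is here called the reserve, the gap in the mass balance: 74.1%. A dead end and a balance give the same flat line, but a balance can pay its reserve back when its conditions change. Cedar adds no Z and could draw on this reserve, so the reckoning here leaves cedar open, as the runs do not show temperature.

The forecast gave 22.5% for now, 22% after cedar, 34% after maple, and chose maple. Its guess for cedar was that “A plateau that looks like an equilibrium, or a spent sink, should shift little with temperature”.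

The flask gives 22.0% at 8.0 d, and oak moves Q by −0.075 percentage points. Cedar reaches 72.1%, a gain of 50 points, and maple reaches 35.4%, a gain of 13 points, so cedar wins.

    Z ⇌ L (K = 0.420, k = 0.290 h⁻¹, Ea = 100 kJ mol⁻¹, ΔH = −3.00 kJ mol⁻¹)
    2 Z → E (k = 0.0550 M⁻¹ h⁻¹, Ea = 66.0 kJ mol⁻¹)
    Z + Q ⇌ D, settled at all times (K = 55.0 M⁻¹, ΔH = −33.0 kJ mol⁻¹)
    Z ⇌ Q (K = 4.60, k = 0.930 h⁻¹, Ea = 95.0 kJ mol⁻¹, ΔH = 24.0 kJ mol⁻¹)
    X ⇌ Q, rate k5*(cs5 - [Q]) while solid is left; crystals form when [Q] > cs5 (solubility = 0.0590 M, k = 3.40 h⁻¹)
    Z ⇌ G (K = 19.0, k = 0.380 h⁻¹, Ea = 92.0 kJ mol⁻¹, ΔH = −57.0 kJ mol⁻¹)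
    (constants at 25 °C)

Of the reserve of 74.1%, G holds 65.9% at 8.00 d. Q stands so low in this flask mainly because Q falls back to Z: in the run without that step, Q at 8.0 d is 97.3% against 22.0%. Cedar's gain rests on two returns acting together, each of them a part of the reason, G falling back to Z and L falling back to Z: with the first made one-way the gain is −0.013 points, and with the second −2.1 points. In the repeat at 50 °C, the same subtraction leaves a reserve of 17.7%, with Q at 79.3% and G down to 9.72%.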